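The pyranone ring C is disconnected at C2–C3. C2 is both benzylic (ring B) and bound to O1, so in the open form it is simply the CH2 of an aryl benzyl ether, whose doubly activated C–H bond is the ideal target for a metal carbene placed at C3. The key step decomposes an ortho-benzyloxy aryl diazomethyl ketone with a chiral dirhodium tetracarboxylate: enantioselective 1,6 C–H insertion forms C2–C3, closes ring C and sets the C2 stereocentre in one operation. The precursor is a fully substituted ring A acetophenone (2-OBn, 4-OMOM, 3,5-diprenyl), assembled by diiodination and double Suzuki prenylation and converted into the diazoketone by diazo transfer.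

Key step: step 6

Assumption: the route is written for the enantiomer of Rh2(DOSP)4, dirhodium tetrakis[N-(4-dodecylphenylsulfonyl)prolinate], that gives the 2S configuration on this substrate; a test run shows which one this is.

Step 1
Reactants: 1 2,4-dihydroxyacetophenone
Product: 2 1-(2,4-dihydroxy-3,5-diiodophenyl)ethanone
Conditions: NIS (2.1 equiv), p-TsOH·H2O (10 mol %), MeCN, 0 °C to rt
Reagents that add atoms: N-iodosuccinimide, O=C1CCC(=O)N1I
Why: Double electrophilic aromatic iodination; C3 and C5 are the only ring positions ortho or para to both phenolic oxygens, so the 3,5-diiodide should form selectively.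

Step 2
Reactants: 2 1-(2,4-dihydroxy-3,5-diiodophenyl)ethanone
Product: 3 1-[2-hydroxy-3,5-diiodo-4-(methoxymethoxy)phenyl]ethanone
Conditions: MOMCl (1.1 equiv), i-Pr2NEt, CH2Cl2, 0 °C to rt
Reagents that add atoms: chloromethyl methyl ether, COCCl
Why: Williamson-type O-alkylation; the 2-OH is held in a hydrogen bond to the acetyl carbonyl, so the more acidic 4-OH should react selectively with the small electrophile despite its two flanking iodines.

Step 3
Reactants: 3 1-[2-hydroxy-3,5-diiodo-4-(methoxymethoxy)phenyl]ethanone; 4 benzyl bromide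
Product: 5 1-[2-(benzyloxy)-3,5-diiodo-4-(methoxymethoxy)phenyl]ethanone
Conditions: K2CO3, DMF, 60 °C
Reagents that add atoms: benzyl bromide (4), BrCc1ccccc1
Why: Williamson ether synthesis under carbonate conditions that break the chelate; the benzyl group is not a protecting group but the future C2 and ring B.

Step 4
Reactants: 5 1-[2-(benzyloxy)-3,5-diiodo-4-(methoxymethoxy)phenyl]ethanone; 6 prenylboronic acid pinacol ester
Product: 7 1-[2-(benzyloxy)-4-(methoxymethoxy)-3,5-bis(3-methylbut-2-en-1-yl)phenyl]ethanone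
Conditions: 6 (3 equiv), PdCl2(IPent)(3-chloropyridine) (4 mol %; IPent = 1,3-bis[2,6-di(pentan-3-yl)phenyl]imidazol-2-ylidene), KOH (5 M aq), THF, 70 °C
Reagents that add atoms: prenylboronic acid pinacol ester (6), CC(C)=CCB1OC(C)(C)C(C)(C)O1
Why: Double Suzuki–Miyaura allyl–aryl coupling; this bulky NHC–palladium catalyst type is known to couple 3,3-disubstituted allylboronates at the unsubstituted (α) terminus and to accept di-ortho-substituted aryl halides, so both linear prenyl groups should be installed.

Step 5
Reactants: 7 1-[2-(benzyloxy)-4-(methoxymethoxy)-3,5-bis(3-methylbut-2-en-1-yl)phenyl]ethanone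
Product: 9 1-[2-(benzyloxy)-4-(methoxymethoxy)-3,5-bis(3-methylbut-2-en-1-yl)phenyl]-2-diazoethanone, via trifluoroacetyl ketone 8 (not isolated)
Conditions: LiN(SiMe3)2, THF, −78 °C; CF3CO2CH2CF3; cold dilute HCl work-up; then MsN3, Et3N, H2O, MeCN, rt
Reagents that add atoms: 2,2,2-trifluoroethyl trifluoroacetate, O=C(OCC(F)(F)F)C(F)(F)F (its CF3CO group enters 8 and is lost again); methanesulfonyl azide, CS(=O)(=O)N=[N+]=[N-]
Why: Danheiser detrifluoroacetylative diazo transfer, in which the methyl ketone enolate is trifluoroacetylated (Claisen condensation) and the activated 1,3-diketone undergoes Regitz diazo transfer with loss of the trifluoroacetyl group as the N-acylsulfonamide; ethers and prenyl alkenes should be untouched.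

Step 6
Reactants: 9 1-[2-(benzyloxy)-4-(methoxymethoxy)-3,5-bis(3-methylbut-2-en-1-yl)phenyl]-2-diazoethanone
Product: 10 (2S)-7-(methoxymethoxy)-6,8-bis(3-methylbut-2-en-1-yl)-2-phenylchroman-4-one
Conditions: Rh2(DOSP)4 (1 mol %, whichever enantiomer leads to the 2S product), hexanes–CH2Cl2, slow addition of 9, 0 °C to rt
Reagents that add atoms: none
Why: Loss of N2 from 9 at the dirhodium core should give an electrophilic rhodium carbene at C3, which inserts through a concerted, asynchronous three-centre transition state into one benzylic C–H bond of the O1–CH2Ph group, so that C2–C3 forms while the hydrogen passes to C3. The closest known reaction type is the intramolecular C–H insertion of 2-alkoxyaryl α-diazoketones to chroman-4-ones under dirhodium carboxylate catalysis, chiral prolinate catalysts included. Ring C closes as a six-membered ring by 1,6-insertion (ring atoms C3, C4, C4a, C8a, O1, C2); the normally preferred 1,5-site is O1 itself and carries no hydrogen. The C2 stereocentre is controlled by the catalyst alone, whose chiral prolinate ligand sphere selects one of the two enantiotopic benzylic hydrogens. The step needs insertion to win over oxonium ylide formation at O1 with [1,2]-benzyl shift, over Buchner attack on ring B and over cyclopropanation; the C–H bond is doubly activated (lone pair of O1, phenyl), O1 is a weakly nucleophilic aryl ether oxygen, carboxylate rather than copper catalysis disfavours ylides, and both prenyl groups (C6, C8) are meta to the acyl-bearing carbon C4a, so neither alkene can reach C3.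

Step 7
Reactants: 10 (2S)-7-(methoxymethoxy)-6,8-bis(3-methylbut-2-en-1-yl)-2-phenylchroman-4-one
Product: 11 (2S)-7-hydroxy-6,8-bis(3-methylbut-2-en-1-yl)-2-phenylchroman-4-one (7-hydroxy-6,8-diprenylflavanone)
Conditions: HCl (1.25 M in MeOH), MeOH, rt
Reagents that add atoms: none
Why: Acid-catalysed acetal solvolysis (transacetalisation to methanol) should free the phenol; C2 carries an unactivated phenyl ring and should not ionise under these mild conditions, and a short reaction time should keep the prenyl groups from adding the new phenol.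

Compound list
1 | 2,4-dihydroxyacetophenone | CC(=O)c1ccc(O)cc1O | starting material
2 | 1-(2,4-dihydroxy-3,5-diiodophenyl)ethanone | CC(=O)c1cc(I)c(O)c(I)c1O | intermediate
3 | 1-[2-hydroxy-3,5-diiodo-4-(methoxymethoxy)phenyl]ethanone | CC(=O)c1cc(I)c(OCOC)c(I)c1O | intermediate
4 | benzyl bromide | BrCc1ccccc1 | starting material
5 | 1-[2-(benzyloxy)-3,5-diiodo-4-(methoxymethoxy)phenyl]ethanone | CC(=O)c1cc(I)c(OCOC)c(I)c1OCc1ccccc1 | intermediate
6 | prenylboronic acid pinacol ester, 4,4,5,5-tetramethyl-2-(3-methylbut-2-en-1-yl)-1,3,2-dioxaborolane | CC(C)=CCB1OC(C)(C)C(C)(C)O1 | starting material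
7 | 1-[2-(benzyloxy)-4-(methoxymethoxy)-3,5-bis(3-methylbut-2-en-1-yl)phenyl]ethanone | CC(=O)c1cc(CC=C(C)C)c(OCOC)c(CC=C(C)C)c1OCc1ccccc1 | intermediate
8 | 1-[2-(benzyloxy)-4-(methoxymethoxy)-3,5-bis(3-methylbut-2-en-1-yl)phenyl]-4,4,4-trifluorobutane-1,3-dione | O=C(CC(=O)C(F)(F)F)c1cc(CC=C(C)C)c(OCOC)c(CC=C(C)C)c1OCc1ccccc1 | intermediate (not isolated)
9 | 1-[2-(benzyloxy)-4-(methoxymethoxy)-3,5-bis(3-methylbut-2-en-1-yl)phenyl]-2-diazoethanone | [N-]=[N+]=CC(=O)c1cc(CC=C(C)C)c(OCOC)c(CC=C(C)C)c1OCc1ccccc1 | intermediate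
10 | (2S)-7-(methoxymethoxy)-6,8-bis(3-methylbut-2-en-1-yl)-2-phenylchroman-4-one | CC(C)=CCc1cc2c(c(CC=C(C)C)c1OCOC)O[C@H](c1ccccc1)CC2=O | intermediate
11 | (2S)-7-hydroxy-6,8-bis(3-methylbut-2-en-1-yl)-2-phenylchroman-4-one | CC(C)=CCc1cc2c(c(CC=C(C)C)c1O)O[C@H](c1ccccc1)CC2=O | target

Total step count: 7. Longest linear sequence: 7 steps (1 to 11).

Steps most likely to fail

Step 6. The carbene may be captured by the lone pair of O1 (oxonium ylide, then [1,2]-shift of the benzyl group) instead of inserting, or the catalyst may discriminate poorly between the two enantiotopic benzylic hydrogens. The fallback sets out from 3 and comes back at 10. Condensation of 3 with dimethylformamide dimethyl acetal (toluene, 90 °C) should give (E)-3-(dimethylamino)-1-[2-hydroxy-3,5-diiodo-4-(methoxymethoxy)phenyl]prop-2-en-1-one F1. Brief treatment with dilute HCl in CH2Cl2 at rt should cyclise it, with loss of dimethylamine, to 6,8-diiodo-7-(methoxymethoxy)-4H-chromen-4-one F2. Neutral Stille coupling with tributyl(3-methylbut-2-en-1-yl)stannane and Pd(PPh3)4 in DMF at 90 °C (hydroxide would open the chromone) should give 7-(methoxymethoxy)-6,8-bis(3-methylbut-2-en-1-yl)-4H-chromen-4-one F3. Enantioselective conjugate addition of phenylboronic acid then sets C2 and gives 10: Pd(OCOCF3)2, NH4PF6, H2O, ClCH2CH2Cl, 40–60 °C, with the antipode of 4-tert-butyl-2-(pyridin-2-yl)-4,5-dihydrooxazole that delivers the 2S product.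

Step 4. Oxidative addition and transmetalation may be slow at the iodide flanked by two alkoxy groups (protodeiodination), and allyl transposition may deliver the branched 1,1-dimethylallyl isomer. The fallback sets out from 5 and comes back at 7. Stille coupling of 5 with allyltributylstannane (Pd(PPh3)4, DMF, 90 °C) has no regiochemical ambiguity and should give 1-[2-(benzyloxy)-4-(methoxymethoxy)-3,5-di(prop-2-en-1-yl)phenyl]ethanone F4. Double cross-metathesis of F4 with 2-methylbut-2-ene as solvent and second-generation Grubbs catalyst RuCl2(=CHPh)(H2IMes)(PCy3) at 40 °C should convert both allyl groups into prenyl groups and give 7.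

Step 7. The liberated phenol may add to a neighbouring prenyl alkene under acid (chroman formation), or prolonged acid exposure may erode C2 by opening and reclosing of ring C. The fallback sets out from 2 and comes back at 11, carrying the phenol as a fluoride-labile silyl ether so that no acid is needed at the end.
- TBSCl and imidazole in DMF should silylate the unchelated 4-OH of 2 to give 1-[4-(tert-butyldimethylsilyloxy)-2-hydroxy-3,5-diiodophenyl]ethanone F5.
- Mitsunobu benzylation (BnOH, PPh3, DIAD, THF), which avoids carbonate bases that strip aryl silyl ethers, should give 1-[2-(benzyloxy)-4-(tert-butyldimethylsilyloxy)-3,5-diiodophenyl]ethanone F6.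
- Neutral Stille coupling with tributyl(3-methylbut-2-en-1-yl)stannane and Pd(PPh3)4 in DMF at 90 °C should give 1-[2-(benzyloxy)-4-(tert-butyldimethylsilyloxy)-3,5-bis(3-methylbut-2-en-1-yl)phenyl]ethanone F7.
- Diazo transfer as in step 5 should pass through 1-[2-(benzyloxy)-4-(tert-butyldimethylsilyloxy)-3,5-bis(3-methylbut-2-en-1-yl)phenyl]-4,4,4-trifluorobutane-1,3-dione F8 (not isolated) to 1-[2-(benzyloxy)-4-(tert-butyldimethylsilyloxy)-3,5-bis(3-methylbut-2-en-1-yl)phenyl]-2-diazoethanone F9.
- Insertion with Rh2(DOSP)4 of the appropriate handedness, as in step 6, should give (2S)-7-(tert-butyldimethylsilyloxy)-6,8-bis(3-methylbut-2-en-1-yl)-2-phenylchroman-4-one F10.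
- HF·pyridine in THF at 0 °C should then give 11.

Further compounds
F1 | step 6 | (E)-3-(dimethylamino)-1-[2-hydroxy-3,5-diiodo-4-(methoxymethoxy)phenyl]prop-2-en-1-one | CN(C)/C=C/C(=O)c1cc(I)c(OCOC)c(I)c1O
F2 | step 6 | 6,8-diiodo-7-(methoxymethoxy)-4H-chromen-4-one | O=c1ccoc2c(I)c(OCOC)c(I)cc12
F3 | step 6 | 7-(methoxymethoxy)-6,8-bis(3-methylbut-2-en-1-yl)-4H-chromen-4-one | O=c1ccoc2c(CC=C(C)C)c(OCOC)c(CC=C(C)C)cc12
F4 | step 4 | 1-[2-(benzyloxy)-4-(methoxymethoxy)-3,5-di(prop-2-en-1-yl)phenyl]ethanone | CC(=O)c1cc(CC=C)c(OCOC)c(CC=C)c1OCc1ccccc1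
F5 | step 7 | 1-[4-(tert-butyldimethylsilyloxy)-2-hydroxy-3,5-diiodophenyl]ethanone | CC(=O)c1cc(I)c(O[Si](C)(C)C(C)(C)C)c(I)c1O
F6 | step 7 | 1-[2-(benzyloxy)-4-(tert-butyldimethylsilyloxy)-3,5-diiodophenyl]ethanone | CC(=O)c1cc(I)c(O[Si](C)(C)C(C)(C)C)c(I)c1OCc1ccccc1
F7 | step 7 | 1-[2-(benzyloxy)-4-(tert-butyldimethylsilyloxy)-3,5-bis(3-methylbut-2-en-1-yl)phenyl]ethanone | CC(=O)c1cc(CC=C(C)C)c(O[Si](C)(C)C(C)(C)C)c(CC=C(C)C)c1OCc1ccccc1
F8 | step 7 | 1-[2-(benzyloxy)-4-(tert-butyldimethylsilyloxy)-3,5-bis(3-methylbut-2-en-1-yl)phenyl]-4,4,4-trifluorobutane-1,3-dione | O=C(CC(=O)C(F)(F)F)c1cc(CC=C(C)C)c(O[Si](C)(C)C(C)(C)C)c(CC=C(C)C)c1OCc1ccccc1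
F9 | step 7 | 1-[2-(benzyloxy)-4-(tert-butyldimethylsilyloxy)-3,5-bis(3-methylbut-2-en-1-yl)phenyl]-2-diazoethanone | [N-]=[N+]=CC(=O)c1cc(CC=C(C)C)c(O[Si](C)(C)C(C)(C)C)c(CC=C(C)C)c1OCc1ccccc1
F10 | step 7 | (2S)-7-(tert-butyldimethylsilyloxy)-6,8-bis(3-methylbut-2-en-1-yl)-2-phenylchroman-4-one | CC(C)=CCc1cc2c(c(CC=C(C)C)c1O[Si](C)(C)C(C)(C)C)O[C@H](c1ccccc1)CC2=O
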